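**Plan**

1. Retrosynthetic cuts: the C6–O angelate bond (epoxide opening) and the exocyclic C4=CH2 (Peterson olefination) in the six-membered ring; then the C1–C7a bond of the five-membered ring, which returns a cyclobutanol fused at C3a–C7a; last the cyclobutane bonds C2–C7a and C3–C3a ([2+2]) and the cyclohexenone (Michael/aldol).
2. Enabling feature: in the five-membered ring the oxygen-bearing C2 is next to the ethylidene-bearing C1, and C1 is bonded to the ring-fusion carbon C7a. This 2-alkylidenecyclopentan-1-ol array is what a 1-alkenylcyclobutanol (ring C2–C3–C3a–C7a, alkenyl on C2) gives when C7a shifts from C2 to the alkene carbon.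
3. Forward order: six-membered ring first ((S)-cryptone), four-membered ring by enone/ketene acetal photocycloaddition, four-to-five ring expansion that also writes the (Z)-ethylidene, then ring-fusion correction, oxygenation of C5/C6, and the methylidene last.
4. Stereochemistry: C7 from the organocatalytic Michael addition; C7a from photocycloaddition anti to isopropyl; C3a by equilibration next to the C4 ketone; C2 by CBS reduction; ethylidene geometry by anti seleno-migration then syn selenoxide elimination; C5/C6 by hydroxyl-directed epoxidation and trans-diaxial opening.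

Key step: step 8

Remark: hydrindanes are numbered as in the target (C1 ethylidene carbon, C2 acetoxy carbon, C3, C3a, C4 methylidene carbon, C5 carbinol, C6 angelate carbon, C7 isopropyl carbon, C7a); in the bicyclo[4.2.0]octanes C2, C5, C6, C1, C7 and C8 become C4, C7, C7a, C3a, C2 and C3.

**Step 1**
Reactants: 1 3-methylbutanal; 2 but-3-en-2-one
Product: 3 (2S)-5-oxo-2-(propan-2-yl)hexanal
Conditions: (S)-α,α-diphenylprolinol trimethylsilyl ether (5 mol %), ethyl 3,4-dihydroxybenzoate (20 mol %), neat, 4 °C
Reagents that add atoms: none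
Why: Enamine-catalysed Michael addition in which the bulky diphenyl(silyloxy)methyl group shields one face of the E-enamine, so the enone should add from the open face and set the (S) isopropyl-bearing carbon (later C7).

**Step 2**
Reactants: 3 (2S)-5-oxo-2-(propan-2-yl)hexanal
Product: 4 (4S)-4-(propan-2-yl)cyclohex-2-en-1-one ((S)-cryptone)
Conditions: LiOH (cat.), i-PrOH, rt
Reagents that add atoms: none
Why: Intramolecular aldol condensation of the methyl ketone onto the aldehyde followed by dehydration, under hydroxide conditions mild enough that the α-branched stereocentre should survive.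

**Step 3**
Reactants: 4 (S)-cryptone; 5 1,1-diethoxyethene
Product: 7 (1S,5S,6S)-7,7-diethoxy-5-(propan-2-yl)bicyclo[4.2.0]octan-2-one (cis-fused), via trans-fused photoadduct 6 (not isolated)
Conditions: hν (350 nm, Pyrex), pentane, −30 °C; then basic Al2O3, Et2O, rt
Reagents that add atoms: none
Why: Enone–alkene [2+2] photocycloaddition in which the electron-rich ketene acetal adds head-to-tail (acetal carbon on the β-carbon) and anti to the C4 isopropyl group, which sets the future C7a, while alumina epimerises the trans-fused adduct next to the ketone to the cis-fused one.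

**Step 4**
Reactants: 7 cis-fused ketal ketone
Product: 8 cis-fused 7,7-diethoxy-5-isopropylbicyclo[4.2.0]octan-2-ol (2-OH cis to the four-membered ring)
Conditions: NaBH4, MeOH, 0 °C
Reagents that add atoms: none
Why: Borohydride reduction from the convex face masks the ketone as a carbinol whose configuration is of no consequence, since it is reoxidised in step 12.

**Step 5**
Reactants: 8 ketal alcohol
Product: 9 tert-butyldimethylsilyl ether of 8
Conditions: TBSCl, imidazole, DMF, 40 °C
Reagents that add atoms: tert-butyldimethylsilyl chloride, CC(C)(C)[Si](C)(C)Cl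
Why: Standard silylation under non-acidic conditions that leave the ketal intact and protect the carbinol through the organolithium, selenium and hydride steps.

**Step 6**
Reactants: 9 silyl ether ketal
Product: 10 cis-fused 2-(tert-butyldimethylsilyloxy)-5-isopropylbicyclo[4.2.0]octan-7-one
Conditions: PPTS, acetone/H2O, 45 °C
Reagents that add atoms: water, O
Why: Mild acid-catalysed ketal hydrolysis, which a secondary TBS ether should tolerate, frees the cyclobutanone whose carbonyl carbon is bonded to the future C7a.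

**Step 7**
Reactants: 10 cyclobutanone; 11 (Z)-1-bromoprop-1-ene
Product: 12 cis-fused 2-(tert-butyldimethylsilyloxy)-5-isopropyl-7-[(1Z)-prop-1-en-1-yl]bicyclo[4.2.0]octan-7-ol (propenyl on the convex face)
Conditions: 11, t-BuLi (2 equiv), Et2O, −78 °C; then 10, THF, −78 °C
Reagents that add atoms: none
Why: Bromine–lithium exchange with retention of the Z geometry followed by 1,2-addition of the alkenyllithium to the strained cyclobutanone from the convex face; the carbinol configuration is irrelevant because this carbon becomes the ketone in step 8.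

**Step 8**
Reactants: 12 (Z)-propenyl cyclobutanol
Product: 15 cis-fused (1Z)-4-(tert-butyldimethylsilyloxy)-1-ethylidene-7-isopropyloctahydro-2H-inden-2-one, via β-seleno ketone 13 (not isolated), via selenoxide 14 (not isolated)
Conditions: PhSeCl, CH2Cl2, −78 °C; then pyridine, 30 % H2O2, 0 °C to rt
Reagents that add atoms: none
Why: PhSeCl turns the Z-alkene into a seleniranium ion that is opened by a semipinacol 1,2-shift, the more substituted cyclobutane bond (to the future C7a) migrating antiperiplanar to selenium onto the proximal alkene carbon while the carbinol becomes the ketone, so the four-membered ring grows to the cyclopentanone with release of ring strain. The closest known reaction type is the electrophile-induced (halonium or selenium) semipinacol ring expansion of 1-alkenylcyclobutanols, followed by a selenoxide syn-elimination. No ring is closed by a cyclisation: the five-membered ring arises by a suprafacial 1,2-alkyl shift with retention at the migrating ring-fusion carbon. The two transient stereocentres (C1 and the selenium-bearing carbon) are related by anti addition across the Z-alkene, and syn-elimination through the single α-hydrogen translates this relation into the (Z)-ethylidene (methyl syn to the carbonyl) whichever alkene face was attacked. The step needs migration of the secondary ring-fusion carbon rather than the ring CH2, secured by the higher migratory aptitude of the more substituted carbon, and elimination toward the α-CH rather than the methyl group, secured by the acidity of that hydrogen and conjugation with the ketone.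

**Step 9**
Reactants: 15 cis-fused (Z)-enone
Product: 16 cis-fused (1Z,2S)-4-(tert-butyldimethylsilyloxy)-1-ethylidene-7-isopropyloctahydro-1H-inden-2-ol
Conditions: (R)-2-methyl-CBS-oxazaborolidine (20 mol %), catecholborane, toluene, −78 °C
Reagents that add atoms: none
Why: CBS reduction in which the alkylidene-bearing carbon acts as the large group, so the (R)-catalyst should deliver hydride to give the (2S)-allylic alcohol under reagent control, 1,2-selectively and without hydroboration of the alkene.

**Step 10**
Reactants: 16 allylic alcohol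
Product: 17 cis-fused (1Z,2S)-2-acetoxy-4-(tert-butyldimethylsilyloxy)-1-ethylidene-7-isopropyloctahydro-1H-indene
Conditions: Ac2O, pyridine, DMAP (cat.), CH2Cl2, rt
Reagents that add atoms: acetic anhydride, CC(=O)OC(C)=O
Why: Routine acylation installs the C2 acetate of the target before any other hydroxyl group is free.

**Step 11**
Reactants: 17 silyl ether acetate
Product: 18 cis-fused (1Z,2S)-2-acetoxy-1-ethylidene-7-isopropyloctahydro-1H-inden-4-ol
Conditions: HF·pyridine, THF/pyridine, 0 °C to rt
Reagents that add atoms: none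
Why: Buffered fluoride cleaves the secondary silyl ether without touching the allylic acetate.

**Step 12**
Reactants: 18 C4 alcohol
Product: 20 trans-fused (1Z,2S)-2-acetoxy-1-ethylidene-7-isopropyloctahydro-4H-inden-4-one, via cis-fused ketone 19 (not isolated)
Conditions: Dess–Martin periodinane, NaHCO3, CH2Cl2, rt; then DBU, toluene, 50 °C
Reagents that add atoms: none
Why: Dess–Martin oxidation restores the C4 ketone and DBU equilibrates the adjacent C3a through the enolate, the trans-fused hydrindanone with the C1, C3 and isopropyl branches all equatorial being expected to be the more stable isomer (recovered cis-ketone is resubmitted).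

**Step 13**
Reactants: 20 trans-fused ketone
Product: 21 trans-fused (1Z,2S)-2-acetoxy-1-ethylidene-7-isopropyl-1,2,3,3a,7,7a-hexahydro-4H-inden-4-one
Conditions: LiN(SiMe3)2, THF, −78 °C; then PhS(Cl)=N-t-Bu, −78 °C
Reagents that add atoms: none
Why: Kinetic deprotonation at the C5 methylene (less hindered than the C3a methine, and the ketone is more acidic than the acetate) followed by the sulfinimidoyl chloride dehydrogenation of the lithium enolate (Mukaiyama) should give the C5=C6 enone.

**Step 14**
Reactants: 21 enone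
Product: 22 trans-fused tertiary allylic alcohol, 2-acetoxy-1-ethylidene-7-isopropyl-4-[(trimethylsilyl)methyl]-2,3,3a,4,7,7a-hexahydro-1H-inden-4-ol (4-OH trans to the C3a–C3 bond)
Conditions: Me3SiCH2Li, CeCl3, THF, −78 °C
Reagents that add atoms: (trimethylsilyl)methyllithium, [Li]C[Si](C)(C)C
Why: Organocerium 1,2-addition (first half of a Peterson olefination), expected to occur by axial attack on the cyclohexenone past a single syn-axial hydrogen so that the hydroxyl ends equatorial, with the acetate tolerated at −78 °C.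

**Step 15**
Reactants: 22 tertiary allylic alcohol
Product: 23 5,6-epoxide of 22 (epoxide cis to the 4-OH and anti to isopropyl)
Conditions: VO(acac)2 (cat.), t-BuOOH, CH2Cl2, 0 °C to rt
Reagents that add atoms: tert-butyl hydroperoxide, CC(C)(C)OO
Why: Hydroxyl-directed vanadium-catalysed epoxidation delivers oxygen syn to the allylic alcohol, which sets the C5–O bond, and leaves the ethylidene, which has no free hydroxyl, untouched.

**Step 16**
Reactants: 23 epoxy alcohol; 24 angelic acid ((2Z)-2-methylbut-2-enoic acid)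
Product: 25 4,5-dihydroxy-6-angelate, 2-acetoxy-1-ethylidene-4,5-dihydroxy-7-isopropyl-4-[(trimethylsilyl)methyl]octahydro-1H-inden-6-yl (2Z)-2-methylbut-2-enoate
Conditions: 24, Ti(OiPr)4, CH2Cl2, rt
Reagents that add atoms: none
Why: Ti(OiPr)4-mediated opening of a 2,3-epoxy alcohol by a carboxylic acid at the distal carbon (C6), here also the trans-diaxial (Fürst–Plattner) mode, should invert C6 and give the 6-angelate and 5-hydroxyl trans-diaxial as in the target; diaxial opening is known to proceed next to a syn-axial alkyl group.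

**Step 17**
Reactants: 25 β-hydroxysilane
Product: 26 (2S,3aR,5S,6S,7S,7aR)-2-acetoxy-1-[(Z)-ethylidene]-5-hydroxy-4-methylidene-7-(propan-2-yl)octahydro-1H-inden-6-yl (2Z)-2-methylbut-2-enoate (target)
Conditions: aq. HF, MeCN, 0 °C
Reagents that add atoms: none
Why: Acid-induced Peterson elimination of the tertiary β-hydroxysilane gives the exocyclic methylidene regiospecifically, under conditions the esters and the secondary alcohol should survive.

**Compound list**

1 | 3-methylbutanal | CC(C)CC=O | starting material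
2 | but-3-en-2-one | CC(=O)C=C | starting material
3 | (2S)-5-oxo-2-(propan-2-yl)hexanal | CC(=O)CC[C@@H](C(C)C)C=O | intermediate
4 | (4S)-4-(propan-2-yl)cyclohex-2-en-1-one | O=C1CC[C@@H](C(C)C)C=C1 | intermediate
5 | 1,1-diethoxyethene | C=C(OCC)OCC | starting material
6 | trans-fused photoadduct, (1R,5S,6S)-7,7-diethoxy-5-(propan-2-yl)bicyclo[4.2.0]octan-2-one (not isolated) | O=C1CC[C@@H](C(C)C)[C@@H]2C(OCC)(OCC)C[C@@H]12 | intermediate
7 | (1S,5S,6S)-7,7-diethoxy-5-(propan-2-yl)bicyclo[4.2.0]octan-2-one (cis-fused) | O=C1CC[C@@H](C(C)C)[C@@H]2C(OCC)(OCC)C[C@H]12 | intermediate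
8 | cis-fused 7,7-diethoxy-5-isopropylbicyclo[4.2.0]octan-2-ol | O[C@@H]1CC[C@@H](C(C)C)[C@@H]2C(OCC)(OCC)C[C@H]12 | intermediate
9 | tert-butyldimethylsilyl ether of 8 | CC(C)(C)[Si](C)(C)O[C@@H]1CC[C@@H](C(C)C)[C@@H]2C(OCC)(OCC)C[C@H]12 | intermediate
10 | cis-fused 2-(tert-butyldimethylsilyloxy)-5-isopropylbicyclo[4.2.0]octan-7-one | CC(C)(C)[Si](C)(C)O[C@@H]1CC[C@@H](C(C)C)[C@@H]2C(=O)C[C@H]12 | intermediate
11 | (Z)-1-bromoprop-1-ene | C/C=C\Br | starting material
12 | cis-fused 2-(tert-butyldimethylsilyloxy)-5-isopropyl-7-[(1Z)-prop-1-en-1-yl]bicyclo[4.2.0]octan-7-ol | CC(C)(C)[Si](C)(C)O[C@@H]1CC[C@@H](C(C)C)[C@@H]2[C@@](O)(/C=C\C)C[C@H]12 | intermediate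
13 | cis-fused 4-(tert-butyldimethylsilyloxy)-7-isopropyl-1-[1-(phenylselanyl)ethyl]octahydro-2H-inden-2-one (not isolated; one of two C1 epimers that converge) | CC(C)(C)[Si](C)(C)O[C@@H]1CC[C@@H](C(C)C)[C@@H]2[C@@H]([C@@H](C)[Se]c3ccccc3)C(=O)C[C@H]12 | intermediate
14 | selenoxide of 13 (not isolated; configuration at selenium undefined) | CC(C)(C)[Si](C)(C)O[C@@H]1CC[C@@H](C(C)C)[C@@H]2[C@@H]([C@@H](C)[Se](=O)c3ccccc3)C(=O)C[C@H]12 | intermediate
15 | cis-fused (1Z)-4-(tert-butyldimethylsilyloxy)-1-ethylidene-7-isopropyloctahydro-2H-inden-2-one | CC(C)(C)[Si](C)(C)O[C@@H]1CC[C@@H](C(C)C)[C@@H]2/C(=C/C)C(=O)C[C@H]12 | intermediate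
16 | cis-fused (1Z,2S)-4-(tert-butyldimethylsilyloxy)-1-ethylidene-7-isopropyloctahydro-1H-inden-2-ol | CC(C)(C)[Si](C)(C)O[C@@H]1CC[C@@H](C(C)C)[C@@H]2/C(=C/C)[C@@H](O)C[C@H]12 | intermediate
17 | acetate of 16 | CC(C)(C)[Si](C)(C)O[C@@H]1CC[C@@H](C(C)C)[C@@H]2/C(=C/C)[C@@H](OC(C)=O)C[C@H]12 | intermediate
18 | cis-fused (1Z,2S)-2-acetoxy-1-ethylidene-7-isopropyloctahydro-1H-inden-4-ol | O[C@@H]1CC[C@@H](C(C)C)[C@@H]2/C(=C/C)[C@@H](OC(C)=O)C[C@H]12 | intermediate
19 | cis-fused (1Z,2S)-2-acetoxy-1-ethylidene-7-isopropyloctahydro-4H-inden-4-one (not isolated) | O=C1CC[C@@H](C(C)C)[C@@H]2/C(=C/C)[C@@H](OC(C)=O)C[C@H]12 | intermediate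
20 | trans-fused (1Z,2S)-2-acetoxy-1-ethylidene-7-isopropyloctahydro-4H-inden-4-one | O=C1CC[C@@H](C(C)C)[C@@H]2/C(=C/C)[C@@H](OC(C)=O)C[C@@H]12 | intermediate
21 | trans-fused (1Z,2S)-2-acetoxy-1-ethylidene-7-isopropyl-1,2,3,3a,7,7a-hexahydro-4H-inden-4-one | O=C1C=C[C@@H](C(C)C)[C@@H]2/C(=C/C)[C@@H](OC(C)=O)C[C@@H]12 | intermediate
22 | trans-fused 2-acetoxy-1-ethylidene-7-isopropyl-4-[(trimethylsilyl)methyl]-2,3,3a,4,7,7a-hexahydro-1H-inden-4-ol | C[Si](C)(C)C[C@@]1(O)C=C[C@@H](C(C)C)[C@@H]2/C(=C/C)[C@@H](OC(C)=O)C[C@@H]12 | intermediate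
23 | 5,6-epoxide of 22 (cis to the 4-OH) | C[Si](C)(C)C[C@@]1(O)[C@@H]3O[C@@H]3[C@@H](C(C)C)[C@@H]2/C(=C/C)[C@@H](OC(C)=O)C[C@@H]12 | intermediate
24 | angelic acid, (2Z)-2-methylbut-2-enoic acid | C/C=C(/C)C(=O)O | starting material
25 | 2-acetoxy-1-ethylidene-4,5-dihydroxy-7-isopropyl-4-[(trimethylsilyl)methyl]octahydro-1H-inden-6-yl (2Z)-2-methylbut-2-enoate | C[Si](C)(C)C[C@@]1(O)[C@H](O)[C@@H](OC(=O)/C(C)=C\C)[C@@H](C(C)C)[C@@H]2/C(=C/C)[C@@H](OC(C)=O)C[C@@H]12 | intermediate
26 | (2S,3aR,5S,6S,7S,7aR)-2-acetoxy-1-[(Z)-ethylidene]-5-hydroxy-4-methylidene-7-(propan-2-yl)octahydro-1H-inden-6-yl (2Z)-2-methylbut-2-enoate | C=C1[C@H](O)[C@@H](OC(=O)/C(C)=C\C)[C@@H](C(C)C)[C@@H]2/C(=C/C)[C@@H](OC(C)=O)C[C@@H]12 | target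

**Totals and risks**

Total step count: 17. Longest linear sequence: 17 steps (from 1).

Steps most likely to fail:

Step 8. What may go wrong: shift of the ring CH2 in place of the ring-fusion carbon, or loss of the anti/syn relay (enolisation at the α-carbon of the β-seleno ketone before the syn-elimination, or elimination toward the methyl group), giving regio- or E/Z-isomeric enones. The fallback sets out from 10 and returns at 15. Ketone 10 is treated with HC≡CMgBr (THF, −78 °C) to give the ethynyl carbinol F1. N-Iodosuccinimide in hexafluoroisopropanol/CH2Cl2 then triggers the iodonium-induced ring expansion, in which the ring-fusion carbon and iodine add anti across the alkyne, to give the (Z)-iodomethylidene ketone F2. Negishi coupling of F2 with Me2Zn and Pd(PPh3)4 proceeds with retention and gives 15, the geometry now being fixed in a configurationally stable vinyl iodide.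

Step 12. What may go wrong: an unfavourable position of the cis/trans equilibrium at the ring fusion, because the exocyclic double bond next to C7a lowers the usual preference for the trans-hydrindanone. The fallback sets out from 4 and returns at 20, taking the trans ring fusion kinetically from the photocycloaddition. Enone 4 and 5 are irradiated as in step 3 without the alumina treatment, and the crude photolysate is reduced at −78 °C (NaBH4, CeCl3, MeOH). The trans-fused alcohol F3 is separated from 8 and silylated to the silyl ether F4. Hydrolysis (PPTS, acetone/H2O) gives the trans-fused cyclobutanone F5, and (Z)-prop-1-enyllithium adds to give the carbinol F6. PhSeCl, then pyridine/H2O2, expand the ring through the β-seleno ketone F7 and its selenoxide F8 to the trans-fused (Z)-enone F9. CBS reduction gives the alcohol F10, acetylation the acetate F11, HF·pyridine the C4 alcohol F12, and Dess–Martin oxidation of F12 gives 20 without epimerisation.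

Step 14. What may go wrong: poor facial selectivity in the addition to the enone carbonyl; equatorial attack would place the directing hydroxyl, and with it the epoxide, on the wrong face. The fallback sets out from 21 and returns at 23. Luche reduction (NaBH4, CeCl3, MeOH, −78 °C; reliably axial hydride delivery) gives the allylic alcohol F13 with the hydroxyl equatorial. VO(acac)2/t-BuOOH epoxidises syn to it to give the epoxy alcohol F14, and Dess–Martin oxidation gives the epoxy ketone F15. Me3SiCH2Li/CeCl3 then adds to F15 anti to the epoxide oxygen and gives 23.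

**Further compounds**

F1 | step 8 | cis-fused 2-(tert-butyldimethylsilyloxy)-7-ethynyl-5-isopropylbicyclo[4.2.0]octan-7-ol | CC(C)(C)[Si](C)(C)O[C@@H]1CC[C@@H](C(C)C)[C@@H]2[C@@](O)(C#C)C[C@H]12
F2 | step 8 | cis-fused (1Z)-4-(tert-butyldimethylsilyloxy)-1-(iodomethylidene)-7-isopropyloctahydro-2H-inden-2-one | CC(C)(C)[Si](C)(C)O[C@@H]1CC[C@@H](C(C)C)[C@@H]2/C(=C/I)C(=O)C[C@H]12
F3 | step 12 | trans-fused 7,7-diethoxy-5-isopropylbicyclo[4.2.0]octan-2-ol | O[C@@H]1CC[C@@H](C(C)C)[C@@H]2C(OCC)(OCC)C[C@@H]12
F4 | step 12 | tert-butyldimethylsilyl ether of F3 | CC(C)(C)[Si](C)(C)O[C@@H]1CC[C@@H](C(C)C)[C@@H]2C(OCC)(OCC)C[C@@H]12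
F5 | step 12 | trans-fused 2-(tert-butyldimethylsilyloxy)-5-isopropylbicyclo[4.2.0]octan-7-one | CC(C)(C)[Si](C)(C)O[C@@H]1CC[C@@H](C(C)C)[C@@H]2C(=O)C[C@@H]12
F6 | step 12 | trans-fused 2-(tert-butyldimethylsilyloxy)-5-isopropyl-7-[(1Z)-prop-1-en-1-yl]bicyclo[4.2.0]octan-7-ol | CC(C)(C)[Si](C)(C)O[C@@H]1CC[C@@H](C(C)C)[C@@H]2[C@@](O)(/C=C\C)C[C@@H]12
F7 | step 12 | trans-fused 4-(tert-butyldimethylsilyloxy)-7-isopropyl-1-[1-(phenylselanyl)ethyl]octahydro-2H-inden-2-one | CC(C)(C)[Si](C)(C)O[C@@H]1CC[C@@H](C(C)C)[C@@H]2[C@@H]([C@@H](C)[Se]c3ccccc3)C(=O)C[C@@H]12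
F8 | step 12 | selenoxide of F7 | CC(C)(C)[Si](C)(C)O[C@@H]1CC[C@@H](C(C)C)[C@@H]2[C@@H]([C@@H](C)[Se](=O)c3ccccc3)C(=O)C[C@@H]12
F9 | step 12 | trans-fused (1Z)-4-(tert-butyldimethylsilyloxy)-1-ethylidene-7-isopropyloctahydro-2H-inden-2-one | CC(C)(C)[Si](C)(C)O[C@@H]1CC[C@@H](C(C)C)[C@@H]2/C(=C/C)C(=O)C[C@@H]12
F10 | step 12 | trans-fused (1Z,2S)-4-(tert-butyldimethylsilyloxy)-1-ethylidene-7-isopropyloctahydro-1H-inden-2-ol | CC(C)(C)[Si](C)(C)O[C@@H]1CC[C@@H](C(C)C)[C@@H]2/C(=C/C)[C@@H](O)C[C@@H]12
F11 | step 12 | acetate of F10 | CC(C)(C)[Si](C)(C)O[C@@H]1CC[C@@H](C(C)C)[C@@H]2/C(=C/C)[C@@H](OC(C)=O)C[C@@H]12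
F12 | step 12 | trans-fused (1Z,2S)-2-acetoxy-1-ethylidene-7-isopropyloctahydro-1H-inden-4-ol | O[C@@H]1CC[C@@H](C(C)C)[C@@H]2/C(=C/C)[C@@H](OC(C)=O)C[C@@H]12
F13 | step 14 | trans-fused 2-acetoxy-1-ethylidene-7-isopropyl-2,3,3a,4,7,7a-hexahydro-1H-inden-4-ol (4-OH trans to the C3a–C3 bond) | O[C@@H]1C=C[C@@H](C(C)C)[C@@H]2/C(=C/C)[C@@H](OC(C)=O)C[C@@H]12
F14 | step 14 | 5,6-epoxide of F13 (cis to the 4-OH) | O[C@@H]1[C@@H]3O[C@@H]3[C@@H](C(C)C)[C@@H]2/C(=C/C)[C@@H](OC(C)=O)C[C@@H]12
F15 | step 14 | trans-fused 2-acetoxy-5,6-epoxy-1-ethylidene-7-isopropyloctahydro-4H-inden-4-one | O=C1[C@@H]3O[C@@H]3[C@@H](C(C)C)[C@@H]2/C(=C/C)[C@@H](OC(C)=O)C[C@@H]12
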